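## Retrosynthetic overview

1. Mitorubrinic acid (13) ⇐ one-pot acidolysis of a tert-butyl ester and two MOM ethers in 12.
2. 12 ⇐ C7–O ester bond and the C7 stereocentre formed together: enantioselective acyloxylative dearomatisation of 2-benzopyrylium 8 with protected orsellinic acid 11, catalysed by a chiral aryl-λ3-iodane.
3. 8 ⇐ 6-endo cycloisomerisation of o-alkynylbenzaldehyde 7, which forms the pyran ring on the purchased benzene ring.
4. 7 ⇐ Sonogashira coupling of iodoresorcinaldehyde 3 (from 1 by directed ortho-iodination, then demethylation) with enynoate 6 (HWE).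
5. Ring order: benzene ring bought → pyrylium ring closed → carbocycle dearomatised last; the orsellinate ring is bought.

Assumptions: compounds 1, 4, 5 and 9 are taken as catalogue chemicals. The facial sense of the catalyst on this new substrate class cannot be predicted with confidence, so the (R,R)-catalyst is written as giving 7R; if the sense is opposite, the (S,S)-catalyst is used and nothing else changes.

Catalyst (not numbered): (R,R)-Cat-I = 2,2'-[(2-iodo-1,3-phenylene)bis(oxy)]bis[N-mesityl-(2R)-propanamide], SMILES `C[C@@H](Oc1cccc(O[C@H](C)C(=O)Nc2c(C)cc(C)cc2C)c1I)C(=O)Nc1c(C)cc(C)cc1C`.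

## Route

**Step 1**
Reactants: 1, 2,4-dimethoxy-3-methylbenzaldehyde
Product: 2, 6-iodo-2,4-dimethoxy-3-methylbenzaldehyde
Conditions: LiN(Me)CH2CH2NMe2 (1.1 equiv), THF, −20 °C; n-BuLi (3 equiv), −20 °C, overnight; I2, −78 °C → rt; aq. Na2S2O3 / dilute acid work-up
Reagents that add atoms: iodine, `II`
Why: Comins directed ortho-metalation: the in situ α-amino alkoxide masks the aldehyde and its chelating side arm directs lithiation to C6 (C3 is blocked by methyl), and iodine quench followed by hydrolysis returns the aldehyde.

**Step 2**
Reactants: 2, 6-iodo-2,4-dimethoxy-3-methylbenzaldehyde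
Product: 3, 2,4-dihydroxy-6-iodo-3-methylbenzaldehyde
Conditions: BBr3 (4 equiv), CH2Cl2, −78 °C → rt; MeOH/H2O quench
Reagents that add atoms: none
Why: Lewis-acid aryl methyl ether cleavage (carbonyl-assisted at the ortho OMe); the aryl iodide and aldehyde are inert to BBr3 at these temperatures.

**Step 3**
Reactants: 4, 3-(trimethylsilyl)prop-2-ynal; 5, tert-butyl diethylphosphonoacetate
Product: 6, tert-butyl (2E)-pent-2-en-4-ynoate
Conditions: 5, NaH, THF, 0 °C; 4, −78 → 0 °C; then K2CO3 (cat.), MeOH, 0 °C (one pot); used as a solution
Reagents that add atoms: none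
Why: Horner–Wadsworth–Emmons olefination with a stabilised phosphonate gives the (E)-enoate, and mild methanolysis removes the alkynyl TMS group without touching the tert-butyl ester.

**Step 4**
Reactants: 3, 2,4-dihydroxy-6-iodo-3-methylbenzaldehyde; 6, tert-butyl (2E)-pent-2-en-4-ynoate
Product: 7, tert-butyl (2E)-5-(2-formyl-3,5-dihydroxy-4-methylphenyl)pent-2-en-4-ynoate
Conditions: PdCl2(PPh3)2 (3 mol %), CuI (5 mol %), Et3N, THF, rt, degassed
Reagents that add atoms: none
Why: Sonogashira coupling of an aryl iodide at room temperature tolerates free phenols and the aldehyde; a tertiary amine base avoids aza-Michael addition to the enynoate, and the (E)-alkene is untouched.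

**Step 5**
Reactants: 7, tert-butyl (2E)-5-(2-formyl-3,5-dihydroxy-4-methylphenyl)pent-2-en-4-ynoate
Product: 8, 3-[(1E)-3-tert-butoxy-3-oxoprop-1-en-1-yl]-6,8-dihydroxy-7-methylisochromenylium trifluoroacetate
Conditions: Au(OAc)3 (5 mol %), TFA (5 equiv), ClCH2CH2Cl, rt, 10 min; concentrate, triturate with Et2O; used directly
Reagents that add atoms: trifluoroacetic acid (counter-ion), `OC(=O)C(F)(F)F`
Why: π-acid-catalysed 6-endo-dig cycloisomerisation of an o-alkynylbenzaldehyde, in which the formyl oxygen attacks the gold-activated alkyne to give the aromatic 2-benzopyrylium; the short exposure to dilute TFA spares the tert-butyl ester.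

**Step 6**
Reactants: 9, methyl 2,4-dihydroxy-6-methylbenzoate (methyl orsellinate)
Product: 10, methyl 2,4-bis(methoxymethoxy)-6-methylbenzoate
Conditions: NaH (2.5 equiv), MOMCl (2.5 equiv), DMF, 0 °C → rt
Reagents that add atoms: chloromethyl methyl ether, `COCCl`
Why: Williamson-type O-alkylation of both phenoxides; NaH is used to overcome the hydrogen-bonded 2-OH.

**Step 7**
Reactants: 10, methyl 2,4-bis(methoxymethoxy)-6-methylbenzoate
Product: 11, 2,4-bis(methoxymethoxy)-6-methylbenzoic acid
Conditions: KOH, MeOH/H2O, 80 °C; citric acid to pH 4 at 0 °C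
Reagents that add atoms: potassium hydroxide (carboxyl OH oxygen), `[K+].[OH-]`
Why: Saponification of a hindered benzoate needs heat but MOM ethers are base-stable; mild acidification keeps them intact.

**Step 8** (key step)
Reactants: 8, the benzopyrylium trifluoroacetate; 11, 2,4-bis(methoxymethoxy)-6-methylbenzoic acid
Product: 12, tert-butyl (2E)-3-[(7R)-7-{[2,4-bis(methoxymethoxy)-6-methylbenzoyl]oxy}-7-methyl-6,8-dioxo-7,8-dihydro-6H-isochromen-3-yl]prop-2-enoate
Conditions: (R,R)-Cat-I (10 mol %), dry mCPBA (1.2 equiv, syringe pump over 6 h), 11 (3.0 equiv, 1.0 equiv of it as the sodium salt to neutralise the trifluoroacetate), 4 Å MS, CHCl3, −20 °C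
Reagents that add atoms: none (mCPBA is only the terminal oxidant)
Why: Proposed new method: mCPBA oxidises the C2-symmetric lactamide iodoarene to Ar*I(O2CAr')2, the 6,8-dioxygenated anhydrobase of 8 exchanges onto iodine through O8/O6, and the orsellinate ligand is transferred to C7 (the carbon flanked by both oxygens) on the face left open by the hydrogen-bonded chiral pocket as Ar*I is reductively expelled, which sets 7R and forms the hindered ester in one event; the closest known reactions are the racemic Wessely-type Pb(OAc)4 acetoxylation and IBX oxidation of 2-benzopyrylium salts to azaphilones and the enantioselective intramolecular Kita-type spirolactonisation of naphthols and phenols with the same catalyst class and mCPBA, neither of which is an intermolecular enantioselective acyloxylation with an external carboxylic acid on a benzopyrylium.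

**Step 9**
Reactants: 12, the protected azaphilone
Product: 13, mitorubrinic acid, (2E)-3-[(7R)-7-(2,4-dihydroxy-6-methylbenzoyl)oxy-7-methyl-6,8-dioxo-7,8-dihydro-6H-isochromen-3-yl]prop-2-enoic acid
Conditions: TFA/CH2Cl2 (1:4), 1,3-dimethoxybenzene (5 equiv), 0 °C → rt; reverse-phase purification
Reagents that add atoms: none
Why: Global acidolysis (tert-butyl ester by E1 loss of isobutene, MOM acetals by oxocarbenium cleavage with a cation scavenger); the azaphilone core and the quaternary C7 ester are acid-stable and C7 cannot epimerise.

## Compound list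

1 | 2,4-dimethoxy-3-methylbenzaldehyde | `COc1ccc(C=O)c(OC)c1C` | starting material
2 | 6-iodo-2,4-dimethoxy-3-methylbenzaldehyde | `COc1cc(I)c(C=O)c(OC)c1C` | intermediate
3 | 2,4-dihydroxy-6-iodo-3-methylbenzaldehyde | `Cc1c(O)cc(I)c(C=O)c1O` | intermediate
4 | 3-(trimethylsilyl)prop-2-ynal | `C[Si](C)(C)C#CC=O` | starting material
5 | tert-butyl diethylphosphonoacetate | `CCOP(=O)(OCC)CC(=O)OC(C)(C)C` | starting material
6 | tert-butyl (2E)-pent-2-en-4-ynoate | `C#C/C=C/C(=O)OC(C)(C)C` | intermediate
7 | tert-butyl (2E)-5-(2-formyl-3,5-dihydroxy-4-methylphenyl)pent-2-en-4-ynoate | `Cc1c(O)cc(C#C/C=C/C(=O)OC(C)(C)C)c(C=O)c1O` | intermediate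
8 | 3-[(1E)-3-tert-butoxy-3-oxoprop-1-en-1-yl]-6,8-dihydroxy-7-methylisochromenylium trifluoroacetate | `Cc1c(O)cc2cc(/C=C/C(=O)OC(C)(C)C)[o+]cc2c1O.[O-]C(=O)C(F)(F)F` | intermediate
9 | methyl 2,4-dihydroxy-6-methylbenzoate (methyl orsellinate) | `COC(=O)c1c(C)cc(O)cc1O` | starting material
10 | methyl 2,4-bis(methoxymethoxy)-6-methylbenzoate | `COCOc1cc(C)c(C(=O)OC)c(OCOC)c1` | intermediate
11 | 2,4-bis(methoxymethoxy)-6-methylbenzoic acid | `COCOc1cc(C)c(C(=O)O)c(OCOC)c1` | intermediate
12 | tert-butyl (2E)-3-[(7R)-7-{[2,4-bis(methoxymethoxy)-6-methylbenzoyl]oxy}-7-methyl-6,8-dioxo-7,8-dihydro-6H-isochromen-3-yl]prop-2-enoate | `COCOc1cc(C)c(C(=O)O[C@]2(C)C(=O)C=C3C=C(/C=C/C(=O)OC(C)(C)C)OC=C3C2=O)c(OCOC)c1` | intermediate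
13 | mitorubrinic acid | `Cc1cc(O)cc(O)c1C(=O)O[C@]1(C)C(=O)C=C2C=C(/C=C/C(=O)O)OC=C2C1=O` | target

## Summary

Total steps: 9 (main line 1, 2, 4, 5, 8, 9; side branches 3 and 6–7).
Longest linear sequence: 6 steps (1 → 2 → 3 → 7 → 8 → 12 → 13).

Steps most likely to fail:

1. **Step 8 (proposed new step).** Risks: m-chlorobenzoate transferred in place of 11 (partly countered by excess 11 and the low solubility of m-chlorobenzoic acid in cold CHCl3), racemic background oxidation of the anhydrobase by mCPBA, modest ee, or attack at C5. Fallback with known chemistry: hydroxylative dearomatisation at the aldehyde stage by established azaphilone methods, either an FAD-dependent monooxygenase, chosen by screening for the (7R)-alcohol, on the 6-(2-oxoalkyl) analogue of 7 (metal-free, cyclises spontaneously to the (7R)-7-hydroxy azaphilone) or Cu/sparteine/O2 on 7 followed by buffered Cu(I) cycloisomerisation. The tertiary alcohol is then acylated with the acid chloride of 11 (Et3N/DMAP) before step 9. This costs one extra step.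

2. **Step 5.** Risks: the conjugated ester may steer the oxygen attack toward 5-exo (isobenzofuran) instead of 6-endo, and the tert-butyl ester may be partly lost. Fallback: couple 3 with a simple 1,3-enyne such as (E)-pent-3-en-1-yne, carry the propenyl azaphilone through cycloisomerisation and dearomatisation, and install the acrylate at the end by olefin cross-metathesis with tert-butyl acrylate, as used for side-chain variation in the mitorubrin family.

3. **Step 1.** Risks: competing lithiation at C5 (ortho to the 4-OMe) or butyllithium addition giving low yield. Fallback: electrophilic substitution in place of metalation: Vilsmeier–Haack formylation of 5-bromo-1,3-dimethoxy-2-methylbenzene (its two open positions are equivalent) gives 6-bromo-2,4-dimethoxy-3-methylbenzaldehyde. BBr3 demethylation and Sonogashira coupling of the bromide at 50–60 °C then follow.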